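## The problem

Pilosanol N is (+)-catechin (rings A, B and C) whose C8 carries a CH2 bridge to a second, fully substituted phloroglucinol ring (ring D). One remark on the reading of the structure: the bridge sits on the ring A carbon between C7–OH and C8a–O1, so it is taken as C8, and the flavan is (2R,3S), the configuration of (+)-catechin. The only stereocenters are C2 and C3 of ring C, trans to each other. They are remote from the flat ring D and can direct nothing there, so they are best taken from the chiral pool and kept away from conditions that open ring C or epimerise the benzylic C2. Two questions of position remain: the bridge must be at C8 and not at the almost equally nucleophilic C6, and the six substituents of ring D must follow in the order OMe, Me, OH, CH2, OH, acetyl. Once unmasked, the catechol and both phloroglucinol rings are sensitive to air and base, and the CH2 between two trioxygenated arenes can be cleaved by strong protic or Lewis acids, so the protecting groups must leave under neutral conditions. The enabling feature is the pattern of ring D: the CH2-bearing carbon lies between two oxygenated carbons, then come the methyl carbon, the methoxy carbon, and a sixth carbon whose acetyl group can be added last. A vinylketene–ynol ether benzannulation delivers exactly this sequence (phenol carbon, alkyne substituent, siloxy carbon, two substituted carbons, CH). The two alkyne carbons can therefore be the CH2-bearing carbon and one oxygenated neighbour, and the other four carbons can come from a cyclobutenone that already holds methyl and methoxy.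

## Retrosynthesis

**Unmasking (26 from 25 from 24).** Only O–benzyl and O–silyl bonds are cut. The four phenols of the catechin part are held as benzyl ethers in 25 and are released last by neutral hydrogenolysis, so the free polyphenol 26 never meets base or fluoride. The two silyl ethers of 24 (aryl OTIPS on ring D, OTBS at C3) are cut one step earlier with buffered fluoride. The forward steps must leave the aryl ketone and the C2–O1 benzylic ether alone.

**Acetyl group (24 from 23, 22 and 21).** The ring D–acetyl bond is cut. In 21 the acetyl position is the only unsubstituted carbon of ring D and is ortho to the one free phenol. A Fries rearrangement or a Friedel–Crafts acetylation would be shorter. Both need Lewis acids that threaten the benzyl ethers, the silyl ethers and the diarylmethane bridge, and both release an acylium species that the equally electron-rich C6 of ring A could capture. A phenoxide-directed route is therefore preferred: magnesium-mediated ortho-formylation to 22, methyl addition to 23 and oxidation to 24. This costs one more step, and in return the C–C bond is formed only at the carbon ortho to the free OH.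

**Ring D (21 from 10 and 16).** This is the key cut. Two bonds between the fragments are broken: the one between the CH2-bearing carbon and the phenol carbon, and the one between the siloxy carbon and the methyl carbon. What remains is siloxyalkyne 10 (two ring carbons, the bridge and the whole protected catechin) and 3-methoxy-2-methylcyclobutenone 16 (four ring carbons with Me, OMe and the future phenol oxygen). The alternative of joining a finished ring D to catechin by arene alkylation would need the hexasubstituted ring to be made regioselectively by classical phloroglucinol chemistry and would reopen the C6/C8 question. Here ring D is grown on a handle already fixed at C8, and its substitution order follows from the mechanism. The forward reaction must control one orientation only, that of the ketene–alkyne [2+2] step.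

**Siloxyalkyne (10 from 7).** The alkyne C–C bond is cut back to arylacetic ester 7. An ester gives a lithium ynolate with one added carbon (Kowalski homologation), and a bulky silyl chloride traps it on oxygen. The ester is far simpler than the ynol ether and is a stable, storable intermediate. The forward step must add dibromomethyllithium to the ester faster than it enolises the benzylic CH2.

**C8–CH2 bond (7 from 4 and 5).** The aryl–CH2 bond at C8 is cut to aryl bromide 4 and the zinc enolate 6 of ethyl bromoacetate 5. A palladium-catalysed coupling of a Reformatsky reagent brings in the two-carbon ester in one step under nearly neutral conditions. Allylation followed by oxidative cleavage would take three steps.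

**Protected catechin (4 from 3, 2 and 1).** Bromide 4 comes from (+)-catechin 1 by phenol benzylation (2), C8 bromination (3) and silylation of O3. Bromination of the tetrabenzyl ether at C8 is a reliable, position-selective reaction, so the C6/C8 question is settled here, before ring D exists.

**Cyclobutenone (16 from 15, 14, 11 and 12).** The four-membered ring is cut into dichloroketene 13 (from trichloroacetyl chloride 11) and 1-ethoxypropyne 12. Their [2+2] cycloaddition gives 14 with methyl next to the carbonyl. Zinc removes both chlorines (15), and exchange of OEt for OMe gives 16. All three steps use cheap C2 and C3 reagents.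

## Roads not taken

**Alternative 1: ring A built by a Wolff-based vinylketene benzannulation.** The cut removes four bonds of ring A (C6–C7, C8a–C4a, C5–C6, C8a–C8). Irradiation of ring D diazo ketone A1 with chiral siloxyalkyne A2 would give a vinylketene by Wolff rearrangement, and the same cascade as in the chosen plan would deliver phenol A3 with a free C8a hydroxyl. Ring C would then be closed by displacement at the benzylic C2 with inversion, which turns the syn diol of A3 into the 2,3-trans flavan.

- Merits: the route is fully convergent, the bridge is at C8 by construction, and ring D arrives with its acetyl group, so no late acylation is needed. In these respects it is better than the chosen plan, and it is also the better basis for analogues of rings A and B.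
- Weak points: A1 presupposes a finished hexasubstituted ring D, so the regiochemical problem of that ring is pushed back into classical phloroglucinol chemistry. The diazo transfer and the photolysis must tolerate an aryl methyl ketone. Both stereocenters have to be made (asymmetric dihydroxylation) and one inverted at an easily ionised benzylic carbon next to a hindered phenol. The step count is clearly higher.
- Comparison: the chosen plan sets against this the free supply of rings A, B and C with both stereocenters from catechin, and a benzannulation that solves the ring D pattern rather than requiring it.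

**Alternative 2: ring C closed at O1–C8a by palladium-catalysed etherification.** The cut is the aryl ether bond. The C2 hydroxyl of the anti-diol monoether A4 would couple intramolecularly with the C8a triflate to give hepta-O-benzyl pilosanol N A5.

- Merits: both stereocenters are set in an open chain and are not touched by the ring closure (the new bond is made at the arene). The endgame is a single hydrogenolysis, which is cleaner than the two-stage unmasking of the chosen plan.
- Weak points: A4 contains the whole carbon skeleton, including ring D and a ring A in which one of three oxygens must be singled out as triflate. The triflate is flanked on both sides, which slows oxidative addition and reductive elimination. The secondary benzylic alkoxide on palladium can undergo beta-hydride elimination to a ketone. The anti diol needs its own asymmetric construction.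
- Comparison: the chosen plan has a longer endgame, but it reaches the bond-forming stage in far fewer steps and does not need a preformed ring D.

**Alternative 3: ring C by hetero-Diels–Alder reaction of an ortho-quinone methide.** The cut removes O1–C2 and C3–C4. The quinone methide generated from salicyl alcohol A6 would add to (E)-styrylboronate A7 to give the trans-3-boryl flavan A8, and oxidation of the C–B bond with retention would give the 3-hydroxyl.

- Merits: two bonds, ring C and the trans relationship (from the E alkene) are made in one step. This is the shortest construction of ring C of all four plans, and in convergence it surpasses the chosen one.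
- Weak points: nothing in A6 or A7 controls the absolute configuration, and a single enantiomer is required. An enantioselective version with a vinylboronate as the two-carbon partner would have to be developed, or a resolution accepted. The boronate is only a moderately electron-rich partner, so dimerisation of the quinone methide competes. Ring D is again needed ready-made.
- Comparison: the chosen plan makes more functional-group changes on the catechin core, but its absolute and relative configuration are never in question.

Key step: step 9

## Route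

In the names below, Fl stands for the (2R,3S)-5,7-bis(benzyloxy)-2-[3,4-bis(benzyloxy)phenyl]-3-(tert-butyldimethylsilyloxy)chroman-8-yl group, that is 5,7,3',4'-tetra-O-benzyl-3-O-TBS-(+)-catechin-8-yl.

Step 1
Reactants: 1 (+)-catechin
Product: 2 5,7,3',4'-tetra-O-benzyl-(+)-catechin [(2R,3S)-5,7-bis(benzyloxy)-2-[3,4-bis(benzyloxy)phenyl]chroman-3-ol]
Conditions: BnBr, K2CO3, DMF, 0 °C → rt
Reagents that add atoms: benzyl bromide, BrCc1ccccc1
Why: Williamson etherification of the four phenols; carbonate does not deprotonate the secondary alcohol, and the low temperature limits C-benzylation and C2 epimerisation.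

Step 2
Reactants: 2 5,7,3',4'-tetra-O-benzyl-(+)-catechin
Product: 3 8-bromo-5,7,3',4'-tetra-O-benzyl-(+)-catechin (2R,3S)
Conditions: NBS, CH2Cl2, −78 °C → rt
Reagents that add atoms: N-bromosuccinimide, O=C1CCC(=O)N1Br
Why: Electrophilic aromatic bromination; with one equivalent at low temperature the 5,7-dibenzyloxy flavan reacts at C8, the more nucleophilic of the two open ring A carbons, which fixes the later position of the bridge.

Step 3
Reactants: 3 8-bromo-5,7,3',4'-tetra-O-benzyl-(+)-catechin
Product: 4 8-bromo-5,7,3',4'-tetra-O-benzyl-3-O-(tert-butyldimethylsilyl)-(+)-catechin (Fl–Br)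
Conditions: TBSCl, imidazole, DMF, rt
Reagents that add atoms: tert-butyldimethylsilyl chloride, CC(C)(C)[Si](C)(C)Cl
Why: Standard silylation of the secondary C3 alcohol; the TBS ether removes the only acidic proton before the organometallic steps and is stable to them.

Step 4
Reactants: 4 Fl–Br; 5 ethyl bromoacetate
Product: 7 ethyl 2-Fl-acetate, via Reformatsky reagent 6 (not isolated)
Conditions: 5, Zn dust (TMSCl-activated), THF, 40 °C; then 4, Pd2(dba)3 (cat.), XPhos, THF, 65 °C
Reagents that add atoms: none
Why: Zinc insertion gives the Reformatsky reagent, which couples with the aryl bromide under zerovalent palladium catalysis (Negishi-type arylation of a zinc ester enolate); the bulky electron-rich biarylphosphine is chosen for oxidative addition into the hindered, electron-rich C8–Br bond, and the nearly neutral zinc enolate leaves benzyl and silyl ethers untouched.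

Step 5
Reactants: 7 ethyl 2-Fl-acetate
Product: 10 Fl–CH2–C≡C–OSi(i-Pr)3 [8-(3-triisopropylsilyloxyprop-2-ynyl) derivative], via dibromo enolate 8 (not isolated), via lithium ynolate 9 (not isolated)
Conditions: CH2Br2, LiTMP, THF, −78 °C, then 7; LiHMDS, −78 °C; n-BuLi, −78 °C → rt; TIPSCl, 0 °C → rt
Reagents that add atoms: dibromomethane, BrCBr; triisopropylsilyl chloride, CC(C)[Si](Cl)(C(C)C)C(C)C
Why: Kowalski ester homologation stopped at the ynolate: dibromomethyllithium adds to the ester, the dibromo ketone enolate undergoes bromine–lithium exchange and 1,2-shift of the Fl–CH2 group to the lithium ynolate, and the bulky silyl chloride traps the ynolate on oxygen to give the siloxyalkyne.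

Step 6
Reactants: 11 trichloroacetyl chloride; 12 1-ethoxypropyne
Product: 14 4,4-dichloro-3-ethoxy-2-methylcyclobut-2-en-1-one, via dichloroketene 13 (not isolated)
Conditions: Zn–Cu couple, Et2O/DME, rt
Reagents that add atoms: none
Why: Reductive dechlorination gives dichloroketene, which undergoes [2+2] cycloaddition with the ynol ether; the nucleophilic methyl-bearing alkyne carbon bonds to the ketene carbonyl carbon, which places methyl next to C=O and ethoxy at C3, and DME binds the zinc chloride formed.

Step 7
Reactants: 14 4,4-dichloro-3-ethoxy-2-methylcyclobut-2-en-1-one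
Product: 15 3-ethoxy-2-methylcyclobut-2-en-1-one
Conditions: Zn dust, AcOH, TMEDA, EtOH, 0 °C → rt
Reagents that add atoms: none
Why: Zinc reduction of the alpha,alpha-dichloro ketone via the zinc enolate, the standard way of removing both chlorines from dichloroketene–alkyne adducts; the vinylogous ester is not affected.

Step 8
Reactants: 15 3-ethoxy-2-methylcyclobut-2-en-1-one
Product: 16 3-methoxy-2-methylcyclobut-2-en-1-one
Conditions: MeOH (solvent), TsOH·H2O (cat.), rt
Reagents that add atoms: methanol, CO
Why: Acid-catalysed alkoxy exchange of a vinylogous ester by addition of methanol at C3 and loss of ethanol, the alcohol counterpart of the known mild hydrolysis of 3-alkoxycyclobutenones; the large excess of methanol drives the equilibrium.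

Step 9
Reactants: 10 Fl–CH2–C≡C–OSi(i-Pr)3; 16 3-methoxy-2-methylcyclobut-2-en-1-one
Product: 21 2-(Fl-methyl)-5-methoxy-4-methyl-3-(triisopropylsilyloxy)phenol, via vinylketene 17 (not isolated), via vinylcyclobutenone 18 (not isolated), via dienylketene 19 (not isolated), via cyclohexadienone 20 (not isolated)
Conditions: 16 (2 equiv), toluene, 80 °C → 110 °C, sealed tube
Reagents that add atoms: none
Why: Danheiser benzannulation: thermal four-electron opening of the strained ring of 16 gives vinylketene 17, whose ketene carbonyl carbon is attacked by the CH2-bearing carbon of the polarised siloxyalkyne while the methyl-bearing ketene carbon bonds to the siloxy carbon, a ketene–ynol ether [2+2] that gives 18. Strain release drives a second four-electron opening to dienylketene 19, in which the ketene carbon and the CH2 terminus of the methoxyvinyl group are cis across the central double bond. Ring D closes by a thermally allowed disrotatory six-electron electrocyclisation between these two termini to give 20, and enolisation to the phenol makes the sequence irreversible. No stereocenter is created: the quaternary carbon of 18 is transient, and C2 and C3 of the flavan are remote spectators under neutral thermal conditions. The selectivity that matters is the orientation of the [2+2] step, and it is secured by the oxygen polarisation of the alkyne, which makes the carbon remote from oxygen the nucleophile. As a result OH and OTIPS flank the bridge, methyl and methoxy follow, and the one unsubstituted carbon lies between OH and OMe. The closest known reaction type is the cyclobutenone–siloxyalkyne synthesis of resorcinol monosilyl ethers.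

Step 10
Reactants: 21 2-(Fl-methyl)-5-methoxy-4-methyl-3-(triisopropylsilyloxy)phenol
Product: 22 3-(Fl-methyl)-2-hydroxy-6-methoxy-5-methyl-4-(triisopropylsilyloxy)benzaldehyde
Conditions: MgCl2, Et3N, (CH2O)n, THF, reflux
Reagents that add atoms: paraformaldehyde (as formaldehyde), C=O
Why: Casnati–Skattebøl ortho-formylation: the magnesium phenoxide delivers formaldehyde to the only free ortho carbon and a second formaldehyde oxidises the hydroxymethyl group by hydride transfer; ring A has no free phenol, so its C6–H is not touched, and no acid is present.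

Step 11
Reactants: 22 3-(Fl-methyl)-2-hydroxy-6-methoxy-5-methyl-4-(triisopropylsilyloxy)benzaldehyde
Product: 23 1-[3-(Fl-methyl)-2-hydroxy-6-methoxy-5-methyl-4-(triisopropylsilyloxy)phenyl]ethan-1-ol (both epimers at the carbinol carbon)
Conditions: MeMgBr (3 equiv), THF, −78 °C → 0 °C; aq. NH4Cl
Reagents that add atoms: methylmagnesium bromide, C[Mg]Br
Why: Grignard addition to the aldehyde after deprotonation of the phenol by the first equivalent; the new carbinol stereocenter is formed without control and is removed in step 12.

Step 12
Reactants: 23 1-[3-(Fl-methyl)-2-hydroxy-6-methoxy-5-methyl-4-(triisopropylsilyloxy)phenyl]ethan-1-ol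
Product: 24 1-[3-(Fl-methyl)-2-hydroxy-6-methoxy-5-methyl-4-(triisopropylsilyloxy)phenyl]ethan-1-one
Conditions: MnO2 (activated, excess), CH2Cl2, rt
Reagents that add atoms: none
Why: Neutral heterogeneous oxidation of an electron-rich benzylic alcohol to the ortho-hydroxyaryl ketone; both ortho and the para position of the phenol are substituted, so ring oxidation is not expected.

Step 13
Reactants: 24 1-[3-(Fl-methyl)-2-hydroxy-6-methoxy-5-methyl-4-(triisopropylsilyloxy)phenyl]ethan-1-one
Product: 25 1-[3-{[(2R,3S)-5,7-bis(benzyloxy)-2-[3,4-bis(benzyloxy)phenyl]-3-hydroxychroman-8-yl]methyl}-2,4-dihydroxy-6-methoxy-5-methylphenyl]ethan-1-one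
Conditions: TBAF, AcOH, THF, 0 °C → rt
Reagents that add atoms: none
Why: Fluoride cleaves the aryl TIPS ether (activated by the para acetyl group) and the secondary TBS ether; the acetic acid buffer keeps the acylphloroglucinol from strongly basic conditions, and C2 cannot epimerise while the ring B phenols are benzylated.

Step 14
Reactants: 25 tetra-O-benzyl pilosanol N
Product: 26 pilosanol N
Conditions: H2 (1 atm), Pd(OH)2/C, THF/MeOH, rt
Reagents that add atoms: none
Why: Neutral hydrogenolysis of the four aryl benzyl ethers; the hydrogen-bonded ortho-hydroxyaryl ketone of an acylphloroglucinol is reluctant to reduce, and stopping at full debenzylation avoids hydrogenolysis of the C2–O1 bond.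

## Compound list

1 | (+)-catechin, (2R,3S)-2-(3,4-dihydroxyphenyl)chromane-3,5,7-triol | O[C@H]1Cc2c(O)cc(O)cc2O[C@@H]1c1ccc(O)c(O)c1 | starting material
2 | 5,7,3',4'-tetra-O-benzyl-(+)-catechin (2R,3S) | c1c(OCc2ccccc2)cc(OCc2ccccc2)c2c1O[C@H](c1ccc(OCc3ccccc3)c(OCc3ccccc3)c1)[C@@H](O)C2 | intermediate
3 | 8-bromo-5,7,3',4'-tetra-O-benzyl-(+)-catechin (2R,3S) | Brc1c(OCc2ccccc2)cc(OCc2ccccc2)c2c1O[C@H](c1ccc(OCc3ccccc3)c(OCc3ccccc3)c1)[C@@H](O)C2 | intermediate
4 | 8-bromo-5,7,3',4'-tetra-O-benzyl-3-O-(tert-butyldimethylsilyl)-(+)-catechin (Fl–Br) | Brc1c(OCc2ccccc2)cc(OCc2ccccc2)c2c1O[C@H](c1ccc(OCc3ccccc3)c(OCc3ccccc3)c1)[C@@H](O[Si](C)(C)C(C)(C)C)C2 | intermediate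
5 | ethyl bromoacetate | CCOC(=O)CBr | starting material
6 | bromo(2-ethoxy-2-oxoethyl)zinc (Reformatsky reagent) | CCOC(=O)C[Zn]Br | intermediate
7 | ethyl 2-Fl-acetate | CCOC(=O)Cc1c(OCc2ccccc2)cc(OCc2ccccc2)c2c1O[C@H](c1ccc(OCc3ccccc3)c(OCc3ccccc3)c1)[C@@H](O[Si](C)(C)C(C)(C)C)C2 | intermediate
8 | lithium 1,1-dibromo-3-Fl-prop-1-en-2-olate (dibromo ketone enolate) | [Li]OC(=C(Br)Br)Cc1c(OCc2ccccc2)cc(OCc2ccccc2)c2c1O[C@H](c1ccc(OCc3ccccc3)c(OCc3ccccc3)c1)[C@@H](O[Si](C)(C)C(C)(C)C)C2 | intermediate
9 | lithium 3-Fl-prop-1-yn-1-olate (ynolate) | [Li]OC#CCc1c(OCc2ccccc2)cc(OCc2ccccc2)c2c1O[C@H](c1ccc(OCc3ccccc3)c(OCc3ccccc3)c1)[C@@H](O[Si](C)(C)C(C)(C)C)C2 | intermediate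
10 | Fl–CH2–C≡C–OSi(i-Pr)3, 8-(3-triisopropylsilyloxyprop-2-ynyl) derivative of protected catechin | CC(C)[Si](C(C)C)(C(C)C)OC#CCc1c(OCc2ccccc2)cc(OCc2ccccc2)c2c1O[C@H](c1ccc(OCc3ccccc3)c(OCc3ccccc3)c1)[C@@H](O[Si](C)(C)C(C)(C)C)C2 | intermediate
11 | trichloroacetyl chloride | O=C(Cl)C(Cl)(Cl)Cl | starting material
12 | 1-ethoxypropyne | CC#COCC | starting material
13 | dichloroketene | O=C=C(Cl)Cl | intermediate
14 | 4,4-dichloro-3-ethoxy-2-methylcyclobut-2-en-1-one | O=C1C(C)=C(OCC)C1(Cl)Cl | intermediate
15 | 3-ethoxy-2-methylcyclobut-2-en-1-one | O=C1CC(OCC)=C1C | intermediate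
16 | 3-methoxy-2-methylcyclobut-2-en-1-one | O=C1CC(OC)=C1C | intermediate
17 | 3-methoxy-2-methylbuta-1,3-dien-1-one (vinylketene) | O=C=C(C)C(OC)=C | intermediate
18 | 2-(Fl-methyl)-4-(1-methoxyvinyl)-4-methyl-3-(triisopropylsilyloxy)cyclobut-2-en-1-one (both configurations at C4, transient) | C=C(OC)C1(C)C(=O)C(Cc2c(OCc3ccccc3)cc(OCc3ccccc3)c3c2O[C@H](c2ccc(OCc4ccccc4)c(OCc4ccccc4)c2)[C@@H](O[Si](C)(C)C(C)(C)C)C3)=C1O[Si](C(C)C)(C(C)C)C(C)C | intermediate
19 | 2-(Fl-methyl)-5-methoxy-4-methyl-3-(triisopropylsilyloxy)hexa-1,3,5-trien-1-one (dienylketene, ketene carbon and methoxyvinyl group cis) | O=C=C(Cc1c(OCc2ccccc2)cc(OCc2ccccc2)c2c1O[C@H](c1ccc(OCc3ccccc3)c(OCc3ccccc3)c1)[C@@H](O[Si](C)(C)C(C)(C)C)C2)/C(O[Si](C(C)C)(C(C)C)C(C)C)=C(C)\C(OC)=C | intermediate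
20 | 2-(Fl-methyl)-5-methoxy-4-methyl-3-(triisopropylsilyloxy)cyclohexa-2,4-dien-1-one | O=C1CC(OC)=C(C)C(O[Si](C(C)C)(C(C)C)C(C)C)=C1Cc1c(OCc2ccccc2)cc(OCc2ccccc2)c2c1O[C@H](c1ccc(OCc3ccccc3)c(OCc3ccccc3)c1)[C@@H](O[Si](C)(C)C(C)(C)C)C2 | intermediate
21 | 2-(Fl-methyl)-5-methoxy-4-methyl-3-(triisopropylsilyloxy)phenol | COc1cc(O)c(Cc2c(OCc3ccccc3)cc(OCc3ccccc3)c3c2O[C@H](c2ccc(OCc4ccccc4)c(OCc4ccccc4)c2)[C@@H](O[Si](C)(C)C(C)(C)C)C3)c(O[Si](C(C)C)(C(C)C)C(C)C)c1C | intermediate
22 | 3-(Fl-methyl)-2-hydroxy-6-methoxy-5-methyl-4-(triisopropylsilyloxy)benzaldehyde | COc1c(C=O)c(O)c(Cc2c(OCc3ccccc3)cc(OCc3ccccc3)c3c2O[C@H](c2ccc(OCc4ccccc4)c(OCc4ccccc4)c2)[C@@H](O[Si](C)(C)C(C)(C)C)C3)c(O[Si](C(C)C)(C(C)C)C(C)C)c1C | intermediate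
23 | 1-[3-(Fl-methyl)-2-hydroxy-6-methoxy-5-methyl-4-(triisopropylsilyloxy)phenyl]ethan-1-ol (both carbinol epimers) | COc1c(C(C)O)c(O)c(Cc2c(OCc3ccccc3)cc(OCc3ccccc3)c3c2O[C@H](c2ccc(OCc4ccccc4)c(OCc4ccccc4)c2)[C@@H](O[Si](C)(C)C(C)(C)C)C3)c(O[Si](C(C)C)(C(C)C)C(C)C)c1C | intermediate
24 | 1-[3-(Fl-methyl)-2-hydroxy-6-methoxy-5-methyl-4-(triisopropylsilyloxy)phenyl]ethan-1-one | COc1c(C(C)=O)c(O)c(Cc2c(OCc3ccccc3)cc(OCc3ccccc3)c3c2O[C@H](c2ccc(OCc4ccccc4)c(OCc4ccccc4)c2)[C@@H](O[Si](C)(C)C(C)(C)C)C3)c(O[Si](C(C)C)(C(C)C)C(C)C)c1C | intermediate
25 | 5,7,3',4'-tetra-O-benzyl pilosanol N (2R,3S) | COc1c(C(C)=O)c(O)c(Cc2c(OCc3ccccc3)cc(OCc3ccccc3)c3c2O[C@H](c2ccc(OCc4ccccc4)c(OCc4ccccc4)c2)[C@@H](O)C3)c(O)c1C | intermediate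
26 | pilosanol N (2R,3S) | COc1c(C)c(O)c(Cc2c(O)cc(O)c3c2O[C@H](c2ccc(O)c(O)c2)[C@@H](O)C3)c(O)c1C(C)=O | target

## Step count and least certain steps

Total step count: 14. Longest linear sequence: 11 steps (steps 1–5 and 9–14 from (+)-catechin); the cyclobutenone branch (steps 6–8) joins at step 9.

**Step 9 (key step).** The donor-substituted cyclobutenone is stabilised as a vinylogous ester, so its ring opening may be slow. At the temperature then needed, the siloxyalkyne may undergo a 1,3-silyl shift to a silylketene or isomerise at the propargylic CH2. A second vinylketene may also acylate the product phenol. The fallback sets out from 10 and comes back at 21. It generates the same vinylketene at room temperature from a diazo ketone instead of a strained ring. Methyl vinyl ether is lithiated (t-BuLi, THF) and acylated with N-methoxy-N-methylpropanamide to give 2-methoxypent-1-en-3-one F1. Detrifluoroacetylative diazo transfer (LiHMDS, 2,2,2-trifluoroethyl trifluoroacetate; then MsN3, Et3N, H2O, MeCN) gives 2-diazo-4-methoxypent-4-en-3-one F2. Irradiation of F2 with 10 in CH2Cl2 causes a Wolff rearrangement to 17, which is carried through 18, 19 and 20 to 21 on mild warming.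

**Step 5.** Dibromomethyllithium may enolise the acidic arylacetate CH2 instead of adding to the carbonyl. During the warm-up, excess butyllithium may metalate C6–H or attack the benzyl ethers. The fallback sets out from 7 and comes back at 10 through the ynolate 9 made by oxidation instead of rearrangement. Reduction with DIBAL-H (CH2Cl2, −78 °C) gives 2-Fl-acetaldehyde F3. The Ohira–Bestmann reagent (K2CO3, MeOH) gives the terminal alkyne 8-(prop-2-ynyl) derivative F4. Deprotonation (n-BuLi, −78 °C), oxidation of the lithium acetylide with lithium tert-butyl peroxide (from t-BuOOH and LiHMDS) to 9, and O-silylation with TIPSCl give 10.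

**Step 4.** Oxidative addition into the C8–Br bond, which is flanked by two oxygen substituents on a very electron-rich ring, may be slow, so that protodebromination or decay of the zinc enolate dominates. The fallback sets out from 4 and comes back at 7 with reversed polarity and no palladium. Bromine–lithium exchange (n-BuLi, THF, −78 °C), addition to ethyl glyoxylate and quenching of the alkoxide with Ac2O give ethyl 2-acetoxy-2-Fl-acetate F5 (both epimers). Reductive removal of the alpha-acetoxy group with SmI2 (THF/MeOH, −78 °C) gives 7.

**Step 8.** Methanol may attack the carbonyl of the strained enone and open the ring to acyclic beta-keto ester derivatives instead of exchanging the alkoxy group. The fallback sets out from 15 and comes back at 16. Hydrolysis with cold dilute aqueous HCl gives 3-hydroxy-2-methylcyclobut-2-en-1-one F6, the enol of the symmetrical 2-methylcyclobutane-1,3-dione. O-methylation with TMSCHN2 (MeOH/toluene, 0 °C) can give only one enol ether, 16.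

**Step 10.** Formylation at the last, crowded position may be slow, and prolonged heating with excess formaldehyde may lead to methoxymethylation of the phenol. The fallback sets out from 21 and comes back at 24, bypassing steps 10–12. Amine-catalysed ortho-bromination of the free phenol (NBS, cat. i-Pr2NH, CH2Cl2, −78 °C) gives 2-bromo-6-(Fl-methyl)-3-methoxy-4-methyl-5-(triisopropylsilyloxy)phenol F7. Stille coupling with tributyl(1-ethoxyvinyl)stannane (Pd(PPh3)4, toluene, 100 °C) gives the 1-ethoxyvinyl arene F8. Brief treatment with dilute aqueous HCl in THF hydrolyses the enol ether to 24.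

## Further compounds

F1 | step 9 | 2-methoxypent-1-en-3-one | C=C(OC)C(=O)CC
F2 | step 9 | 2-diazo-4-methoxypent-4-en-3-one | C=C(OC)C(=O)C(C)=[N+]=[N-]
F3 | step 5 | 2-Fl-acetaldehyde | O=CCc1c(OCc2ccccc2)cc(OCc2ccccc2)c2c1O[C@H](c1ccc(OCc3ccccc3)c(OCc3ccccc3)c1)[C@@H](O[Si](C)(C)C(C)(C)C)C2
F4 | step 5 | 8-(prop-2-ynyl)-5,7,3',4'-tetra-O-benzyl-3-O-TBS-(+)-catechin | C#CCc1c(OCc2ccccc2)cc(OCc2ccccc2)c2c1O[C@H](c1ccc(OCc3ccccc3)c(OCc3ccccc3)c1)[C@@H](O[Si](C)(C)C(C)(C)C)C2
F5 | step 4 | ethyl 2-acetoxy-2-Fl-acetate (both epimers at the acetoxy carbon) | CCOC(=O)C(OC(C)=O)c1c(OCc2ccccc2)cc(OCc2ccccc2)c2c1O[C@H](c1ccc(OCc3ccccc3)c(OCc3ccccc3)c1)[C@@H](O[Si](C)(C)C(C)(C)C)C2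
F6 | step 8 | 3-hydroxy-2-methylcyclobut-2-en-1-one | O=C1CC(O)=C1C
F7 | step 10 | 2-bromo-6-(Fl-methyl)-3-methoxy-4-methyl-5-(triisopropylsilyloxy)phenol | COc1c(Br)c(O)c(Cc2c(OCc3ccccc3)cc(OCc3ccccc3)c3c2O[C@H](c2ccc(OCc4ccccc4)c(OCc4ccccc4)c2)[C@@H](O[Si](C)(C)C(C)(C)C)C3)c(O[Si](C(C)C)(C(C)C)C(C)C)c1C
F8 | step 10 | 2-(1-ethoxyvinyl)-6-(Fl-methyl)-3-methoxy-4-methyl-5-(triisopropylsilyloxy)phenol | COc1c(C(=C)OCC)c(O)c(Cc2c(OCc3ccccc3)cc(OCc3ccccc3)c3c2O[C@H](c2ccc(OCc4ccccc4)c(OCc4ccccc4)c2)[C@@H](O[Si](C)(C)C(C)(C)C)C3)c(O[Si](C(C)C)(C(C)C)C(C)C)c1C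
A1 | alternative 1 | (Z)-5-[3-acetyl-2,6-bis(benzyloxy)-4-methoxy-5-methylphenyl]-3-(benzyloxy)-1-diazopent-3-en-2-one (ring D diazo ketone) | [N-]=[N+]=CC(=O)/C(OCc1ccccc1)=C/Cc1c(OCc2ccccc2)c(C)c(OC)c(C(C)=O)c1OCc1ccccc1
A2 | alternative 1 | triisopropyl({3-[(4S,5S)-5-[3,4-bis(benzyloxy)phenyl]-2,2-dimethyl-1,3-dioxolan-4-yl]prop-1-yn-1-yl}oxy)silane (chiral siloxyalkyne) | CC(C)[Si](C(C)C)(C(C)C)OC#CC[C@@H]1OC(C)(C)O[C@H]1c1ccc(OCc2ccccc2)c(OCc2ccccc2)c1
A3 | alternative 1 | ring A phenol with free C8a hydroxyl, syn-diol acetonide side chain and ring D attached through CH2 | Oc1c(C[C@@H]2OC(C)(C)O[C@H]2c2ccc(OCc3ccccc3)c(OCc3ccccc3)c2)c(O[Si](C(C)C)(C(C)C)C(C)C)cc(OCc2ccccc2)c1Cc1c(OCc2ccccc2)c(C)c(OC)c(C(C)=O)c1OCc1ccccc1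
A4 | alternative 2 | C8a aryl triflate with (2R,3S) anti-diol side chain, C3 benzyl ether and free C2 hydroxyl | COc1c(C)c(OCc2ccccc2)c(Cc2c(OCc3ccccc3)cc(OCc3ccccc3)c(C[C@H](OCc3ccccc3)[C@H](O)c3ccc(OCc4ccccc4)c(OCc4ccccc4)c3)c2OS(=O)(=O)C(F)(F)F)c(OCc2ccccc2)c1C(C)=O
A5 | alternative 2 | hepta-O-benzyl pilosanol N | COc1c(C)c(OCc2ccccc2)c(Cc2c(OCc3ccccc3)cc(OCc3ccccc3)c3c2O[C@H](c2ccc(OCc4ccccc4)c(OCc4ccccc4)c2)[C@@H](OCc2ccccc2)C3)c(OCc2ccccc2)c1C(C)=O
A6 | alternative 3 | ring A salicyl alcohol (C8a hydroxyl, C4a hydroxymethyl) carrying ring D through CH2 | COc1c(C)c(OCc2ccccc2)c(Cc2c(OCc3ccccc3)cc(OCc3ccccc3)c(CO)c2O)c(OCc2ccccc2)c1C(C)=O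
A7 | alternative 3 | (E)-2-[2-(3,4-bis(benzyloxy)phenyl)vinyl]-4,4,5,5-tetramethyl-1,3,2-dioxaborolane | CC1(C)OB(/C=C/c2ccc(OCc3ccccc3)c(OCc3ccccc3)c2)OC1(C)C
A8 | alternative 3 | trans-3-boryl flavan with the full carbon skeleton | COc1c(C)c(OCc2ccccc2)c(Cc2c(OCc3ccccc3)cc(OCc3ccccc3)c3c2O[C@H](c2ccc(OCc4ccccc4)c(OCc4ccccc4)c2)[C@@H](B2OC(C)(C)C(C)(C)O2)C3)c(OCc2ccccc2)c1C(C)=O
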